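**Retrosynthetic overview**

1. The target consists of two 4-oxy-1-methylquinolin-2-one units (A and B) bridged by a cis-fused pyrano[2,3-b]pyran: ring C (fused to A, carries the 2-methylprop-1-enyl group) and ring D (fused to B, gem-dimethyl).
2. Last disconnection, ring C: the aryl ether bond O–C4(A) and the bond C3(A)–CH(alkenyl). This leads back to 4-chloro-1-methylquinolin-2-one and a ring-D fragment with a cis 3-hydroxyl and a 4-[(E)-3-hydroxy-3-methylbutenyl] chain.
3. Enabling feature: C3=C4–O of quinolone A is a vinylogous carbamate. C4 is electrophilic (β to the lactam C2=O) while it bears chloride, and C3 becomes nucleophilic once C4 is O-substituted. The CH–CH=CMe2 unit on ring C is the footprint of a 1,1-dimethylallyl cation held at six-ring distance from that C3.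
4. The cis 3-hydroxy-4-alkenyl array on ring D comes from syn opening of (3S,4S)-N-methylflindersine oxide with an alkynylalane, then trans reduction; the oxide comes from Jacobsen epoxidation.
5. Ring order: D first (Knoevenagel/oxa-6π from 4-hydroxy-1-methylquinolin-2-one and 3-methylbut-2-enal), C last; both pyridone rings are bought.

Key step: step 5

Remark: ring-D positions follow pyrano[3,2-c]quinoline numbering (O-1, C-2 gem-dimethyl, C-3, C-4, lactam C-5, N-6); compounds 6 and 10 are taken as purchased; the sense of induction in step 2 is assigned by analogy with 2,2-dimethylchromenes.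

**Step 1**
Reactants: 1 4-hydroxy-1-methylquinolin-2(1H)-one; 2 3-methylbut-2-enal
Product: 4 N-methylflindersine [2,2,6-trimethyl-2H-pyrano[3,2-c]quinolin-5(6H)-one], via alkylidene dione 3 (not isolated)
Conditions: ethylenediammonium diacetate (10 mol %), toluene, 80 °C
Reagents that add atoms: none
Why: Knoevenagel condensation at C-3 of the 1,3-dicarbonyl-type quinolone gives the 1-oxatriene 3, which closes ring D by oxa-6π electrocyclisation onto the C-4 oxygen (formal [3+3] annulation, the established entry to 2,2-dimethylpyranoquinolinones); no stereocentre is formed.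

**Step 2**
Reactants: 4 N-methylflindersine
Product: 5 (3S,4S)-3,4-epoxy-2,2,6-trimethyl-3,4-dihydro-2H-pyrano[3,2-c]quinolin-5(6H)-one
Conditions: (S,S)-Jacobsen catalyst [(salen)MnCl, C36H52ClMnN2O2, trivalent manganese] (4 mol %), aq NaOCl (pH 11.3), 4-phenylpyridine N-oxide, CH2Cl2, 0 °C
Reagents that add atoms: sodium hypochlorite, [Na+].[O-]Cl
Why: Jacobsen epoxidation of a cis-disubstituted, aryl-conjugated alkene of the 2,2-dimethylchromene class, the best substrate type for this catalyst; the oxo-manganese species transfers oxygen to one enantioface, and the (S,S) catalyst is expected by analogy with 2,2-dimethylchromenes to give the 3S,4S oxirane.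

**Step 3**
Reactants: 5 (3S,4S)-epoxide; 6 trimethyl[(2-methylbut-3-yn-2-yl)oxy]silane
Product: 8 (3S,4S)-3-hydroxy-4-(3-hydroxy-3-methylbut-1-yn-1-yl)-2,2,6-trimethyl-3,4-dihydro-2H-pyrano[3,2-c]quinolin-5(6H)-one, via silyl ether 7 (not isolated)
Conditions: 6, n-BuLi, toluene, 0 °C; Me2AlCl; then 5, −30 → 0 °C; work-up 1 M HCl, THF, rt
Reagents that add atoms: none
Why: the alane binds the oxirane oxygen, the C-4–O bond ionises towards a vinylogous oxocarbenium ion (C-4 is conjugated to the ring-D oxygen through the pyridone C=C), and the alkynyl group is handed over from the aluminate on the face the oxygen has left, the syn (SNi-type) epoxide opening known for alkynylalanes with 1,2-anhydro sugars, so that C-4 keeps its configuration with hydroxyl and alkynyl cis while the gem-dimethyl group shields C-3; the acidic work-up removes the silyl ether.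

**Step 4**
Reactants: 8 (3S,4S)-alkynyl diol
Product: 9 (3S,4S)-3-hydroxy-4-[(1E)-3-hydroxy-3-methylbut-1-en-1-yl]-2,2,6-trimethyl-3,4-dihydro-2H-pyrano[3,2-c]quinolin-5(6H)-one
Conditions: NaAlH2(OCH2CH2OMe)2 (Red-Al), THF, 0 °C → rt; aq potassium sodium tartrate
Reagents that add atoms: none
Why: alkoxide-directed trans-hydroalumination of the propargylic alcohol followed by protonolysis (the standard Red-Al reduction of propargylic alcohols) should give the E-allylic alcohol; no stereocentre is touched and only the alkene geometry is set.

**Step 5**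
Reactants: 9 (3S,4S)-E-allylic diol; 10 4-chloro-1-methylquinolin-2(1H)-one
Product: 12 CNP0107253.2 (R at the alkenyl-bearing carbon of ring C; S at both ring-fusion carbons), via aryl ether 11 (not isolated)
Conditions: NaH (1.1 equiv), THF–DMF (9:1), 0 → 45 °C; then CH2Cl2, CF3CO2H, 0 °C → rt, same flask
Reagents that add atoms: none
Why: The sodium alkoxide of the ring-D C-3 hydroxyl adds to C-4 of 10, the β-carbon of a vinylogous carbamoyl chloride, and expels chloride (addition–elimination, the SNAr-type etherification known for 4-chloro-2-quinolones), which gives ether 11 and turns C-3 of quinolone A into the nucleophilic carbon of an enol ether. Trifluoroacetic acid then ionises the tertiary allylic alcohol to a 1,1-dimethylallyl cation, and C-3 of quinolone A attacks its secondary terminus in an intramolecular Friedel–Crafts allylation (cation–olefin cyclisation), the position at which 4-oxygenated 2-quinolones take up carbon electrophiles; loss of the C-3 proton restores the pyridone. Ring C closes in the 6-(enolendo)-exo-trig mode, with the enol-ether C=C inside the new ring and the remaining allyl double bond outside it, where it becomes the 2-methylprop-1-enyl group; attack at the tertiary terminus would need an eight-membered ring. The new stereocentre is controlled by the two existing ones: the cis ring fusion is fixed by the 3S,4S array of 9, and in either half-chair of the forming ring the alkenyl part of the cation takes the position away from unit B on the adjacent carbon (equatorial when the C-2 quaternary carbon is axial, axial and anti to unit B otherwise), so bond formation should give the R configuration with the alkenyl group trans to unit B. The step needs O-arylation at the secondary and not the tertiary hydroxyl, which the higher acidity and lower hindrance of the secondary alkoxide secure (a tertiary aryl ether would in any case ionise to the same cation), and it needs ring closure to outrun loss of the C-4 proton from the cation, which the six-membered intramolecular trap and the non-basic medium secure.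

**Compound list**

1 | 4-hydroxy-1-methylquinolin-2(1H)-one | Cn1c(=O)cc(O)c2ccccc12 | starting material
2 | 3-methylbut-2-enal | CC(C)=CC=O | starting material
3 | 1-methyl-3-(3-methylbut-2-en-1-ylidene)quinoline-2,4(1H,3H)-dione (alkene isomers) | CC(C)=CC=C1C(=O)N(C)c2ccccc2C1=O | intermediate
4 | N-methylflindersine, 2,2,6-trimethyl-2H-pyrano[3,2-c]quinolin-5(6H)-one | CC1(C)C=Cc2c(O1)c1ccccc1n(C)c2=O | intermediate
5 | (3S,4S)-3,4-epoxy-2,2,6-trimethyl-3,4-dihydro-2H-pyrano[3,2-c]quinolin-5(6H)-one | O1[C@H]2[C@@H]1c1c(c3ccccc3n(C)c1=O)OC2(C)C | intermediate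
6 | trimethyl[(2-methylbut-3-yn-2-yl)oxy]silane | C#CC(C)(C)O[Si](C)(C)C | starting material
7 | (3S,4S)-3-hydroxy-2,2,6-trimethyl-4-{3-methyl-3-[(trimethylsilyl)oxy]but-1-yn-1-yl}-3,4-dihydro-2H-pyrano[3,2-c]quinolin-5(6H)-one | O[C@H]1[C@@H](C#CC(C)(C)O[Si](C)(C)C)c2c(c3ccccc3n(C)c2=O)OC1(C)C | intermediate
8 | (3S,4S)-3-hydroxy-4-(3-hydroxy-3-methylbut-1-yn-1-yl)-2,2,6-trimethyl-3,4-dihydro-2H-pyrano[3,2-c]quinolin-5(6H)-one | O[C@H]1[C@@H](C#CC(C)(C)O)c2c(c3ccccc3n(C)c2=O)OC1(C)C | intermediate
9 | (3S,4S)-3-hydroxy-4-[(1E)-3-hydroxy-3-methylbut-1-en-1-yl]-2,2,6-trimethyl-3,4-dihydro-2H-pyrano[3,2-c]quinolin-5(6H)-one | O[C@H]1[C@@H](/C=C/C(C)(C)O)c2c(c3ccccc3n(C)c2=O)OC1(C)C | intermediate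
10 | 4-chloro-1-methylquinolin-2(1H)-one | Cn1c(=O)cc(Cl)c2ccccc12 | starting material
11 | (3S,4S)-4-[(1E)-3-hydroxy-3-methylbut-1-en-1-yl]-2,2,6-trimethyl-3-[(1-methyl-2-oxo-1,2-dihydroquinolin-4-yl)oxy]-3,4-dihydro-2H-pyrano[3,2-c]quinolin-5(6H)-one | Cn1c(=O)cc(O[C@H]2[C@@H](/C=C/C(C)(C)O)c3c(c4ccccc4n(C)c3=O)OC2(C)C)c2ccccc12 | intermediate
12 | CNP0107253.2: cis-fused bis(pyranoquinolinone); R at the ring-C carbon bearing 2-methylprop-1-enyl (trans to unit B), S at the ring-fusion carbon bonded to the ring-C oxygen, S at the ring-fusion carbon bonded to quinolone B | CC(C)=C[C@H]1c2c(c3ccccc3n(C)c2=O)O[C@H]2[C@@H]1c1c(c3ccccc3n(C)c1=O)OC2(C)C | target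

**Totals**

Total step count: 5. Longest linear sequence: 5 steps (1 → 4 → 5 → 8 → 9 → 12).

**Three steps most likely to fail**

1. Step 3. Process at risk: delivery of the alkynyl group with inversion instead of retention at C-4, or a 1,2-hydride shift of the oxirane to the 3-ketone before C–C bond formation. The fallback sets out from 5 and returns at 7 (and so at 8). The lithium acetylide of 6 with BF3·OEt2 in THF at −78 °C should open the oxirane at C-4 with inversion to the trans alkynyl alcohol F1. Dess–Martin periodinane oxidises it to the 3-ketone F2, in which C-4 (α to the ketone, benzylic and propargylic) epimerises freely. Asymmetric transfer hydrogenation under dynamic kinetic resolution, with RuCl(p-cymene)(TsDPEN) of the ligand enantiomer that gives the 3S carbinol in HCO2H–Et3N, should reduce the ketone anti to the C-4 substituent and funnel both ketone epimers into the cis 3S,4S alcohol 7, which the acidic work-up of step 3 converts into 8.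

2. Step 5. Process at risk: insufficient facial selectivity in the ring closure, loss of the C-4 proton from the allyl cation before cyclisation (erosion of the ring-fusion configuration), O-arylation at the tertiary hydroxyl, or base-induced ring contraction of ring D by the alkoxide. The fallback sets out from 9 and 10 and returns at 12. Ether 11 is isolated after the NaH stage. OsO4 (catalytic) with NaIO4 cleaves its side-chain alkene to the aldehyde F3. BF3·OEt2 then closes ring C by intramolecular Friedel–Crafts hydroxyalkylation at C-3 of quinolone A, giving the ring-C carbinol F4 as a mixture of carbinol epimers. Renewed ionisation with BF3·OEt2 in the presence of (2-methylprop-1-en-1-yl)boronic acid generates the ring-C vinylogous oxocarbenium ion, to which the alkenyl group should add on the convex face, anti to unit B, to give 12. In this variant the stereocentre is set by an external nucleophile on a rigid bicyclic cation and no open-chain allyl cation is involved.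

3. Step 4. Process at risk: hydride attack on the two lactam carbonyls, or sluggish hydroalumination of the hindered tertiary propargylic alkoxide. The fallback sets out from 8 and returns at 9. Ruthenium-catalysed trans-hydrosilylation with [Cp*Ru(MeCN)3]PF6 and (EtO)3SiH in CH2Cl2 should give the Z-vinylsilane F5 (silicon expected on the alkyne carbon remote from the tertiary hydroxyl; either regioisomer serves). Protodesilylation with TBAF and CuI in THF then replaces silicon by hydrogen with retention and gives the E-alkene 9 without any hydride reagent.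

**Further compounds**

F1 | step 3 | (3S,4R)-3-hydroxy-2,2,6-trimethyl-4-{3-methyl-3-[(trimethylsilyl)oxy]but-1-yn-1-yl}-3,4-dihydro-2H-pyrano[3,2-c]quinolin-5(6H)-one | O[C@H]1[C@H](C#CC(C)(C)O[Si](C)(C)C)c2c(c3ccccc3n(C)c2=O)OC1(C)C
F2 | step 3 | 2,2,6-trimethyl-4-{3-methyl-3-[(trimethylsilyl)oxy]but-1-yn-1-yl}-2H-pyrano[3,2-c]quinoline-3,5(4H,6H)-dione (C-4 configurationally labile) | CC1(C)Oc2c(c(=O)n(C)c3ccccc23)C(C#CC(C)(C)O[Si](C)(C)C)C1=O
F3 | step 5 | (3S,4S)-2,2,6-trimethyl-3-[(1-methyl-2-oxo-1,2-dihydroquinolin-4-yl)oxy]-5-oxo-3,4,5,6-tetrahydro-2H-pyrano[3,2-c]quinoline-4-carbaldehyde | Cn1c(=O)cc(O[C@H]2[C@@H](C=O)c3c(c4ccccc4n(C)c3=O)OC2(C)C)c2ccccc12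
F4 | step 5 | ring-C carbinol: the target skeleton with hydroxyl in place of the 2-methylprop-1-enyl group (carbinol epimers, ring fusion 3S,4R) | OC1c2c(c3ccccc3n(C)c2=O)O[C@H]2[C@@H]1c1c(c3ccccc3n(C)c1=O)OC2(C)C
F5 | step 4 | (3S,4S)-3-hydroxy-4-[(1Z)-3-hydroxy-3-methyl-1-(triethoxysilyl)but-1-en-1-yl]-2,2,6-trimethyl-3,4-dihydro-2H-pyrano[3,2-c]quinolin-5(6H)-one | O[C@H]1[C@@H](/C(=C/C(C)(C)O)[Si](OCC)(OCC)OCC)c2c(c3ccccc3n(C)c2=O)OC1(C)C
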